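The route rests on cutting ring A at C1–C2 and C4–C5. C1 and C5 both hang on the quaternary C10, so they map onto the aldehyde and ketone of a non-enolisable β-keto aldehyde, while C2–C3–C4 is acetone. One double aldol condensation welds acetone onto this 1,3-dicarbonyl and closes ring A as a cross-conjugated dienone; its C3 carbonyl then directs gem-dimethylation at C4 and is erased. The precursor is an enantiopure 2-formyl-2-methylcyclohexanone whose second flanking ketone (future C9) is masked as a dioxolane. The C9 ketone later becomes an enol triflate that is joined to a separately built lactone side chain by B-alkyl Suzuki coupling.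

Key step: step 7

Remark: atom labels are labdane numbers (ring A = C1–C5 and C10, ring B = C5–C10, side chain C11–C16, lactone ring carbon C17 with C18H2, C19=O and C20H2O); baker's yeast is taken to give the (2S,3S)-ketol 4, as is established for this substrate class. TBS = tert-butyldimethylsilyl.

**Step 1**
Reactants: 1 2-methylcyclohexane-1,3-dione; 2 allyl bromide
Product: 3 2-allyl-2-methylcyclohexane-1,3-dione
Conditions: 1 M aq. NaOH, rt
Reagents that add atoms: none
Why: C-alkylation of the 1,3-diketone enolate by the allylic bromide (SN2) should give the prochiral 2,2-disubstituted dione, the allyl group serving as a masked formyl group (future C1); no stereocentre is formed.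

**Step 2**
Reactants: 3 2-allyl-2-methylcyclohexane-1,3-dione
Product: 4 (2S,3S)-2-allyl-3-hydroxy-2-methylcyclohexan-1-one
Conditions: baker's yeast (Saccharomyces cerevisiae), sucrose, H2O, 30 °C; chromatography
Reagents that add atoms: none
Why: Enzymatic desymmetrising carbonyl reduction: the yeast ketoreductase reduces one of the two enantiotopic ketones to the (S)-carbinol, and this choice of carbonyl fixes the quaternary carbon (future C10) as 2S; the minor (2R,3S) isomer is removed by chromatography so that C10 stays homochiral after the carbinol is re-oxidised in step 4.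

**Step 3**
Reactants: 4 (2S,3S)-2-allyl-3-hydroxy-2-methylcyclohexan-1-one
Product: 5 (6S,7S)-6-allyl-6-methyl-1,4-dioxaspiro[4.5]decan-7-ol
Conditions: ethylene glycol, TsOH·H2O (cat.), benzene, reflux (Dean–Stark)
Reagents that add atoms: ethylene glycol, OCCO
Why: Acid-catalysed ketalisation with azeotropic removal of water masks the ketone that becomes C9; the hydroxyl, the alkene and the quaternary centre are untouched.

**Step 4**
Reactants: 5 (6S,7S)-6-allyl-6-methyl-1,4-dioxaspiro[4.5]decan-7-ol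
Product: 6 (S)-6-allyl-6-methyl-1,4-dioxaspiro[4.5]decan-7-one
Conditions: (n-Pr4N)RuO4 (cat.), N-methylmorpholine N-oxide, 4 Å molecular sieves, CH2Cl2, rt
Reagents that add atoms: none
Why: Ley–Griffith oxidation of the secondary alcohol gives the ketone that becomes C5; the carbinol stereocentre is intentionally erased and the quaternary C10 cannot epimerise.

**Step 5**
Reactants: 6 (S)-6-allyl-6-methyl-1,4-dioxaspiro[4.5]decan-7-one
Product: 7 (S)-6-methyl-6-[(E)-prop-1-enyl]-1,4-dioxaspiro[4.5]decan-7-one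
Conditions: RuHCl(CO)(PPh3)3 (cat.), toluene, 100 °C
Reagents that add atoms: none
Why: Ruthenium-hydride catalysed olefin isomerisation (hydrometalation/β-hydride elimination) moves the terminal double bond one position inwards and must stop there because C10 is quaternary.

**Step 6**
Reactants: 7 (S)-6-methyl-6-[(E)-prop-1-enyl]-1,4-dioxaspiro[4.5]decan-7-one
Product: 9 (S)-6-methyl-7-oxo-1,4-dioxaspiro[4.5]decane-6-carbaldehyde, via ozonide 8 (not isolated)
Conditions: O3, CH2Cl2, −78 °C; then PPh3, −78 °C → rt; used directly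
Reagents that add atoms: ozone, [O-][O+]=O
Why: Ozonolysis through the Criegee ozonide with reductive work-up cuts the propenyl group down to the one-carbon aldehyde C1; the β-keto aldehyde is non-enolisable, so C10 is configurationally safe.

**Step 7**
Reactants: 9 (S)-6-methyl-7-oxo-1,4-dioxaspiro[4.5]decane-6-carbaldehyde; 10 acetone
Product: 12 (4a'S)-4a'-methyl-4a',6',7',8'-tetrahydro-2'H-spiro[[1,3]dioxolane-2,5'-naphthalen]-2'-one (ring A = C1=C2–C3(=O)–C4=C5, dioxolane at C9), via ketol 11 (not isolated)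
Conditions: acetone (10 equiv), L-proline (30 mol %), DMSO, rt; then pyrrolidine (1 equiv), AcOH (1 equiv), 60 °C, same flask
Reagents that add atoms: none
Why: The proline enamine of acetone should add to the neopentylic, non-enolisable aldehyde (intermolecular aldol, C1–C2) to give ketol 11; the pyrrolidine enamine of its methyl terminus C4 then attacks the ring ketone C5, and two E1cB dehydrations (C4–H/C5–OH and C2–H/C1–OH) deliver the cross-conjugated dienone as the thermodynamic sink. The closest known reaction type is the amine-catalysed double aldol condensation of 2-formyl-2-alkylcyclohexanones with acetone to 4,4-disubstituted cyclohexa-2,5-dienones, the second half being a Robinson/Hajos–Parrish-type closure. Ring A closes by a 6-(enolendo)-exo-trig aldol; any E-enone formed by early dehydration can re-enter through reversible aza-Michael addition of pyrrolidine. No stereocentre is created (the C1 carbinol is erased) and C10, being quaternary, is carried unchanged from 9. The step needs aldehyde-before-ketone chemoselectivity and fused-over-bridged ring closure: the aldehyde is the only unhindered electrophile, only the fused ketol can dehydrate into conjugation, and the hydroxide-free medium avoids retro-Claisen loss of the formyl group.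

**Step 8**
Reactants: 12 dienone
Product: 13 (4a'S)-1',1',4a'-trimethyl-1',4a',6',7'-tetrahydro-2'H-spiro[[1,3]dioxolane-2,5'-naphthalen]-2'-one (4,4-dimethyl-1,5-dien-3-one, dioxolane at C9)
Conditions: KOtBu (3 equiv), MeI (6 equiv), t-BuOH/THF, 0 °C → rt
Reagents that add atoms: iodomethane, CI
Why: Deconjugative α,α-dialkylation of an enone: γ-deprotonation at C6 gives the extended dienolate, which is methylated twice at C4 and leaves the C5=C6 bond out of conjugation; no other acidic position exists (C10 is quaternary) and C4 is not stereogenic.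

**Step 9**
Reactants: 13 4,4-dimethyl-1,5-dien-3-one ketal
Product: 14 (4a'S,8a'S)-1',1',4a'-trimethyloctahydro-2'H-spiro[[1,3]dioxolane-2,5'-naphthalen]-2'-one (trans-fused; 5S,10S)
Conditions: H2 (4 atm), Pd/C, EtOAc, rt
Reagents that add atoms: none
Why: Heterogeneous catalytic hydrogenation saturates the enone C1=C2 bond and the hindered C5=C6 bond; hydrogen should be delivered to C5 from the α face, opposite the axial C10 methyl and the 4β-methyl, which sets the trans ring fusion (5S).

**Step 10**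
Reactants: 14 saturated 3-ketone ketal
Product: 16 (4aS,8aS)-5,5,8a-trimethyloctahydronaphthalen-1(2H)-one, via ketal hydrocarbon 15 (not isolated)
Conditions: N2H4·H2O, KOH, diethylene glycol, 130 → 210 °C; then 3 M aq. HCl, THF, rt
Reagents that add atoms: water, O
Why: Wolff–Kishner reduction (Huang–Minlon procedure) removes the C3 carbonyl through its hydrazone while the dioxolane survives the base, and the aqueous acid then hydrolyses the ketal to the C9 ketone; neither C5 nor C10 is epimerisable.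

**Step 11**
Reactants: 16 (4aS,8aS)-5,5,8a-trimethyloctahydronaphthalen-1(2H)-one
Product: 18 (4aS,8aS)-2,5,5,8a-tetramethyloctahydronaphthalen-1(2H)-one (C2 epimers), via lithium enolate 17 (not isolated)
Conditions: LiN(i-Pr)2, THF, −78 °C; then MeI, −78 → 0 °C
Reagents that add atoms: iodomethane, CI
Why: Kinetic enolate alkylation: the base can only deprotonate C8, since C10 is quaternary, and MeI methylates that enolate; the new C8 centre is of no consequence because it becomes sp2 in step 12.

**Step 12**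
Reactants: 18 (4aS,8aS)-2,5,5,8a-tetramethyloctahydronaphthalen-1(2H)-one
Product: 20 (4aS,8aS)-2,5,5,8a-tetramethyl-3,4,4a,5,6,7,8,8a-octahydronaphthalen-1-yl trifluoromethanesulfonate, via potassium enolate 19 (not isolated)
Conditions: KN(SiMe3)2, THF, −78 → 0 °C; then PhNTf2, 0 °C → rt
Reagents that add atoms: N-phenyl-bis(trifluoromethanesulfonimide), O=S(=O)(N(c1ccccc1)S(=O)(=O)C(F)(F)F)C(F)(F)F
Why: Enol triflate formation: removal of the single remaining α-hydrogen at C8 gives the tetrasubstituted enolate, whose O-sulfonylation fixes the C8=C9 double bond regiospecifically and activates C9 for cross-coupling.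

**Step 13**
Reactants: 21 propargyl alcohol; 22 vinylmagnesium bromide
Product: 24 (Z)-2-(iodomethylidene)but-3-en-1-ol, via vinylmagnesium alkoxide 23 (not isolated)
Conditions: 22 (2.5 equiv), CuI (10 mol %), THF/Et2O, −10 °C → rt; then I2, −78 → 0 °C
Reagents that add atoms: iodine, II
Why: Duboudin copper-catalysed anti-carbomagnesiation of propargyl alcohol: the vinyl group adds to the internal alkyne carbon and magnesium ends on the terminal carbon, held cis to CH2O in a five-membered magnesium alkoxide chelate, so that iodinolysis with retention gives the (Z)-iodide with the future C14 substituent cis to CH2OH.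

**Step 14**
Reactants: 24 (Z)-2-(iodomethylidene)but-3-en-1-ol
Product: 25 tert-butyl{[(2Z)-2-(iodomethylidene)but-3-en-1-yl]oxy}dimethylsilane
Conditions: TBSCl, imidazole, CH2Cl2, 0 °C → rt
Reagents that add atoms: tert-butyldimethylsilyl chloride, CC(C)(C)[Si](C)(C)Cl
Why: Imidazole-promoted silyl ether formation protects the primary allylic alcohol for the organolithium step.

**Step 15**
Reactants: 25 (Z)-vinyl iodide TBS ether; 26 oxirane
Product: 28 (3Z)-4-({[tert-butyl(dimethyl)silyl]oxy}methyl)hexa-3,5-dien-1-ol, via vinyllithium 27 (not isolated)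
Conditions: t-BuLi (2 equiv), Et2O, −78 °C; then oxirane, BF3·OEt2, −78 °C
Reagents that add atoms: none
Why: Iodine–lithium exchange proceeds with retention of alkene geometry and the BF3-activated oxirane is opened by the vinyllithium (SN2) to the homoallylic alcohol; ether at −78 °C should suppress the 1,4-silyl shift (retro-Brook) of the cis-disposed silyloxymethyl group.

**Step 16**
Reactants: 28 homoallylic alcohol
Product: 29 (3Z)-4-({[tert-butyl(dimethyl)silyl]oxy}methyl)hexa-3,5-dienal
Conditions: Dess–Martin periodinane, NaHCO3, CH2Cl2, 0 °C; used crude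
Reagents that add atoms: none
Why: Dess–Martin oxidation under bicarbonate buffer should give the β,γ-unsaturated aldehyde without moving the double bond into conjugation.

**Step 17**
Reactants: 30 4-(tert-butoxy)-4-oxobutanoic acid; 31 (S)-4-benzyloxazolidin-2-one
Product: 33 tert-butyl 4-[(4S)-4-benzyl-2-oxo-1,3-oxazolidin-3-yl]-4-oxobutanoate, via mixed anhydride 32 (not isolated)
Conditions: pivaloyl chloride, Et3N, THF, −20 °C; then 31, LiCl, −20 °C → rt
Reagents that add atoms: none
Why: N-Acylation of the oxazolidinone through the pivaloyl mixed anhydride attaches the succinate unit to the Evans auxiliary; the hindered pivaloyl carbonyl directs attack to the succinyl carbonyl.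

**Step 18**
Reactants: 33 succinate imide; 29 (3Z)-dienal
Product: 35 tert-butyl (3S,4R,6Z)-3-{[(4S)-4-benzyl-2-oxo-1,3-oxazolidin-3-yl]carbonyl}-4-hydroxy-7-({[tert-butyl(dimethyl)silyl]oxy}methyl)nona-6,8-dienoate, via boron enolate 34 (not isolated)
Conditions: Bu2BOTf, i-Pr2NEt, CH2Cl2, −78 → 0 °C; then 29, −78 °C; pH 7 buffer/MeOH/H2O2 work-up, 0 °C
Reagents that add atoms: none
Why: Evans syn-aldol reaction: the Z-boron enolate of the imide (the ester is not enolised) reacts through a Zimmerman–Traxler chair with the aldehyde on the face away from the benzyl group, setting the carbinol C16 and the adjacent C17 as the Evans syn pair (16R,17R of the target), while the tert-butyl ester keeps the aldolate from lactonising.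

**Step 19**
Reactants: 35 aldol adduct
Product: 37 (3S,4R,6Z)-3-{[(4S)-4-benzyl-2-oxo-1,3-oxazolidin-3-yl]carbonyl}-4-{[tert-butyl(dimethyl)silyl]oxy}-7-({[tert-butyl(dimethyl)silyl]oxy}methyl)nona-6,8-dienoic acid, via silyl ester 36 (not isolated)
Conditions: TBSOTf (3 equiv), 2,6-lutidine, CH2Cl2, −78 °C → rt; then aq. citric acid, THF
Reagents that add atoms: tert-butyldimethylsilyl trifluoromethanesulfonate, CC(C)(C)[Si](C)(C)OS(=O)(=O)C(F)(F)F
Why: Silyl triflate chemistry does two jobs, O-silylation of the C16 carbinol and conversion of the tert-butyl ester into a silyl ester with loss of isobutene, the silyl ester being hydrolysed on mildly acidic work-up so that the acid-sensitive diene never meets a strong protic acid.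

**Step 20**
Reactants: 37 silyl ether acid
Product: 39 (4R)-4-[(1R,3Z)-1-{[tert-butyl(dimethyl)silyl]oxy}-4-({[tert-butyl(dimethyl)silyl]oxy}methyl)hexa-3,5-dien-1-yl]oxolan-2-one, via hydroxy acid 38 (not isolated)
Conditions: LiBH4, THF/MeOH, 0 °C; then 1 M aq. citric acid to pH 3, rt
Reagents that add atoms: none
Why: Reductive cleavage of the Evans imide: LiBH4 reduces the exocyclic imide carbonyl to the primary alcohol (C20) and releases the auxiliary while the lithium carboxylate is inert, and acidification closes the γ-lactone (5-exo-trig lactonisation) onto the only free hydroxyl because C16–OH is silylated.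

**Step 21**
Reactants: 39 dienyl lactone; 20 enol triflate
Product: 41 (4R)-4-[(1R,3Z)-1-{[tert-butyl(dimethyl)silyl]oxy}-4-({[tert-butyl(dimethyl)silyl]oxy}methyl)-6-[(4aS,8aS)-2,5,5,8a-tetramethyl-3,4,4a,5,6,7,8,8a-octahydronaphthalen-1-yl]hex-3-en-1-yl]oxolan-2-one, via alkylborane 40 (not isolated)
Conditions: 9-BBN, THF, rt; then 20, PdCl2(dppf) (cat.), AsPh3, Cs2CO3, DMF/H2O, 50 °C
Reagents that add atoms: none
Why: B-alkyl Suzuki–Miyaura coupling: 9-BBN hydroborates only the monosubstituted terminus of the diene (anti-Markovnikov), and the primary alkylborane is transferred to palladium and coupled with the enol triflate with retention of the tetrasubstituted C8=C9 bond, forming C9–C11.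

**Step 22**
Reactants: 41 bis-TBS ether
Product: 42 (4R)-4-[(1R,3Z)-1-hydroxy-4-(hydroxymethyl)-6-[(4aS,8aS)-2,5,5,8a-tetramethyl-3,4,4a,5,6,7,8,8a-octahydronaphthalen-1-yl]hex-3-en-1-yl]oxolan-2-one (target)
Conditions: HF·pyridine, pyridine, THF, 0 °C → rt
Reagents that add atoms: none
Why: Fluoride-mediated desilylation under buffered, mildly acidic conditions frees the allylic and the secondary hydroxyl without translactonisation or migration of the tetrasubstituted double bond.

**Compound list**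

1 | 2-methylcyclohexane-1,3-dione | CC1C(=O)CCCC1=O | starting material
2 | allyl bromide (3-bromoprop-1-ene) | C=CCBr | starting material
3 | 2-allyl-2-methylcyclohexane-1,3-dione | C=CCC1(C)C(=O)CCCC1=O | intermediate
4 | (2S,3S)-2-allyl-3-hydroxy-2-methylcyclohexan-1-one | C=CC[C@]1(C)C(=O)CCC[C@@H]1O | intermediate
5 | (6S,7S)-6-allyl-6-methyl-1,4-dioxaspiro[4.5]decan-7-ol | C=CC[C@]1(C)C2(OCCO2)CCC[C@@H]1O | intermediate
6 | (S)-6-allyl-6-methyl-1,4-dioxaspiro[4.5]decan-7-one | C=CC[C@]1(C)C2(OCCO2)CCCC1=O | intermediate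
7 | (S)-6-methyl-6-[(E)-prop-1-enyl]-1,4-dioxaspiro[4.5]decan-7-one | C/C=C/[C@]1(C)C2(OCCO2)CCCC1=O | intermediate
8 | secondary ozonide of 7: (6S)-6-methyl-6-(5-methyl-1,2,4-trioxolan-3-yl)-1,4-dioxaspiro[4.5]decan-7-one | CC1OOC(O1)[C@]2(C)C3(OCCO3)CCCC2=O | intermediate
9 | (S)-6-methyl-7-oxo-1,4-dioxaspiro[4.5]decane-6-carbaldehyde | O=C[C@]1(C)C2(OCCO2)CCCC1=O | intermediate
10 | acetone | CC(C)=O | starting material
11 | (6S)-6-(1-hydroxy-3-oxobutyl)-6-methyl-1,4-dioxaspiro[4.5]decan-7-one (both carbinol epimers) | CC(=O)CC(O)[C@]1(C)C2(OCCO2)CCCC1=O | intermediate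
12 | (4a'S)-4a'-methyl-4a',6',7',8'-tetrahydro-2'H-spiro[[1,3]dioxolane-2,5'-naphthalen]-2'-one | O=C1C=C[C@@]2(C)C(=C1)CCCC23OCCO3 | intermediate
13 | (4a'S)-1',1',4a'-trimethyl-1',4a',6',7'-tetrahydro-2'H-spiro[[1,3]dioxolane-2,5'-naphthalen]-2'-one | O=C1C=C[C@@]2(C)C(=CCCC23OCCO3)C1(C)C | intermediate
14 | (4a'S,8a'S)-1',1',4a'-trimethyloctahydro-2'H-spiro[[1,3]dioxolane-2,5'-naphthalen]-2'-one (trans-fused) | CC1(C)C(=O)CC[C@@]2(C)[C@H]1CCCC23OCCO3 | intermediate
15 | (4a'S,8a'S)-1',1',4a'-trimethyloctahydro-1'H-spiro[[1,3]dioxolane-2,5'-naphthalene] (trans-fused) | CC1(C)CCC[C@@]2(C)[C@H]1CCCC23OCCO3 | intermediate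
16 | (4aS,8aS)-5,5,8a-trimethyloctahydronaphthalen-1(2H)-one | CC1(C)CCC[C@@]2(C)[C@H]1CCCC2=O | intermediate
17 | lithium enolate of 16 (C8=C9–OLi) | CC1(C)CCC[C@@]2(C)[C@H]1CCC=C2[O-].[Li+] | intermediate
18 | (4aS,8aS)-2,5,5,8a-tetramethyloctahydronaphthalen-1(2H)-one (C2 epimers) | CC1(C)CCC[C@@]2(C)[C@H]1CCC(C)C2=O | intermediate
19 | potassium enolate of 18 (tetrasubstituted C8=C9–OK) | CC1=C([O-])[C@@]2(C)CCCC(C)(C)[C@@H]2CC1.[K+] | intermediate
20 | (4aS,8aS)-2,5,5,8a-tetramethyl-3,4,4a,5,6,7,8,8a-octahydronaphthalen-1-yl trifluoromethanesulfonate | CC1=C(OS(=O)(=O)C(F)(F)F)[C@@]2(C)CCCC(C)(C)[C@@H]2CC1 | intermediate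
21 | propargyl alcohol (prop-2-yn-1-ol) | C#CCO | starting material
22 | vinylmagnesium bromide | C=C[Mg]Br | starting material
23 | bromomagnesium (2Z)-2-[(bromomagnesio)methylidene]but-3-en-1-olate | Br[Mg]OC/C(C=C)=C\[Mg]Br | intermediate
24 | (Z)-2-(iodomethylidene)but-3-en-1-ol | OC/C(C=C)=C\I | intermediate
25 | tert-butyl{[(2Z)-2-(iodomethylidene)but-3-en-1-yl]oxy}dimethylsilane | CC(C)(C)[Si](C)(C)OC/C(C=C)=C\I | intermediate
26 | oxirane (ethylene oxide) | C1CO1 | starting material
27 | (Z)-vinyllithium from 25 | CC(C)(C)[Si](C)(C)OC/C(C=C)=C\[Li] | intermediate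
28 | (3Z)-4-({[tert-butyl(dimethyl)silyl]oxy}methyl)hexa-3,5-dien-1-ol | CC(C)(C)[Si](C)(C)OC/C(C=C)=C\CCO | intermediate
29 | (3Z)-4-({[tert-butyl(dimethyl)silyl]oxy}methyl)hexa-3,5-dienal | CC(C)(C)[Si](C)(C)OC/C(C=C)=C\CC=O | intermediate
30 | 4-(tert-butoxy)-4-oxobutanoic acid (mono-tert-butyl succinate) | CC(C)(C)OC(=O)CCC(=O)O | starting material
31 | (S)-4-benzyloxazolidin-2-one | O=C1N[C@@H](Cc2ccccc2)CO1 | starting material
32 | 4-(tert-butoxy)-4-oxobutanoic pivalic anhydride | CC(C)(C)OC(=O)CCC(=O)OC(=O)C(C)(C)C | intermediate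
33 | tert-butyl 4-[(4S)-4-benzyl-2-oxo-1,3-oxazolidin-3-yl]-4-oxobutanoate | CC(C)(C)OC(=O)CCC(=O)N1[C@@H](Cc2ccccc2)COC1=O | intermediate
34 | (Z)-dibutylboron enolate of 33 | CCCCB(CCCC)O/C(=C\CC(=O)OC(C)(C)C)N1[C@@H](Cc2ccccc2)COC1=O | intermediate
35 | tert-butyl (3S,4R,6Z)-3-{[(4S)-4-benzyl-2-oxo-1,3-oxazolidin-3-yl]carbonyl}-4-hydroxy-7-({[tert-butyl(dimethyl)silyl]oxy}methyl)nona-6,8-dienoate | CC(C)(C)[Si](C)(C)OC/C(C=C)=C\C[C@@H](O)[C@H](CC(=O)OC(C)(C)C)C(=O)N1[C@@H](Cc2ccccc2)COC1=O | intermediate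
36 | tert-butyldimethylsilyl ester of 37 | CC(C)(C)[Si](C)(C)OC/C(C=C)=C\C[C@@H](O[Si](C)(C)C(C)(C)C)[C@H](CC(=O)O[Si](C)(C)C(C)(C)C)C(=O)N1[C@@H](Cc2ccccc2)COC1=O | intermediate
37 | (3S,4R,6Z)-3-{[(4S)-4-benzyl-2-oxo-1,3-oxazolidin-3-yl]carbonyl}-4-{[tert-butyl(dimethyl)silyl]oxy}-7-({[tert-butyl(dimethyl)silyl]oxy}methyl)nona-6,8-dienoic acid | CC(C)(C)[Si](C)(C)OC/C(C=C)=C\C[C@@H](O[Si](C)(C)C(C)(C)C)[C@H](CC(=O)O)C(=O)N1[C@@H](Cc2ccccc2)COC1=O | intermediate
38 | (3R,4R,6Z)-4-{[tert-butyl(dimethyl)silyl]oxy}-3-(hydroxymethyl)-7-({[tert-butyl(dimethyl)silyl]oxy}methyl)nona-6,8-dienoic acid | CC(C)(C)[Si](C)(C)OC/C(C=C)=C\C[C@@H](O[Si](C)(C)C(C)(C)C)[C@H](CC(=O)O)CO | intermediate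
39 | (4R)-4-[(1R,3Z)-1-{[tert-butyl(dimethyl)silyl]oxy}-4-({[tert-butyl(dimethyl)silyl]oxy}methyl)hexa-3,5-dien-1-yl]oxolan-2-one | CC(C)(C)[Si](C)(C)OC/C(C=C)=C\C[C@@H](O[Si](C)(C)C(C)(C)C)[C@H]1COC(=O)C1 | intermediate
40 | B-alkyl-9-borabicyclo[3.3.1]nonane from 39 (boron on C11) | CC(C)(C)[Si](C)(C)OC/C(CCB1C2CCCC1CCC2)=C\C[C@@H](O[Si](C)(C)C(C)(C)C)[C@H]1COC(=O)C1 | intermediate
41 | bis-TBS ether of the target | CC1=C(CC/C(=C/C[C@@H](O[Si](C)(C)C(C)(C)C)[C@H]2COC(=O)C2)CO[Si](C)(C)C(C)(C)C)[C@@]2(C)CCCC(C)(C)[C@@H]2CC1 | intermediate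
42 | (4R)-4-[(1R,3Z)-1-hydroxy-4-(hydroxymethyl)-6-[(4aS,8aS)-2,5,5,8a-tetramethyl-3,4,4a,5,6,7,8,8a-octahydronaphthalen-1-yl]hex-3-en-1-yl]oxolan-2-one | CC1=C(CC/C(=C/C[C@@H](O)[C@H]2COC(=O)C2)CO)[C@@]2(C)CCCC(C)(C)[C@@H]2CC1 | target

**Step count and risks**

Total step count: 22. Longest linear sequence: 14 steps (steps 1–12, 21 and 22).

Most likely to fail, first: step 7. The acyclic ketol may dehydrate to the E-enone faster than it cyclises, or the formyl group may be lost by retro-Claisen cleavage. The fallback separates the two bond formations and fixes the enone geometry first. It sets out from aldehyde 9, which is olefinated in a Still–Gennari-type Horner–Wadsworth–Emmons reaction with bis(2,2,2-trifluoroethyl) (2-oxopropyl)phosphonate (KN(SiMe3)2, 18-crown-6, THF, −78 °C) to the cis-enone (S)-6-methyl-6-[(Z)-3-oxobut-1-enyl]-1,4-dioxaspiro[4.5]decan-7-one F1. Its cis geometry allows direct intramolecular aldol condensation (pyrrolidine, AcOH, toluene, 60 °C), and the route is rejoined at dienone 12.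

Second: step 18. The skipped double bond of dienal 29 may migrate into conjugation under the amine base before C–C bond formation, and diastereoselectivity may erode. The fallback moves the fragment union ahead of the aldol, so that the aldehyde no longer carries a 1,3-diene. It sets out from alcohol 28:
- hydroboration with 9-BBN (2.2 equiv) should give the O-borylated alkylborane F2;
- coupling with triflate 20 (PdCl2(dppf), AsPh3, Cs2CO3, DMF/H2O) gives the homoallylic alcohol (3Z)-4-(TBS-oxymethyl)-6-(decalinyl)hex-3-en-1-ol F3;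
- Dess–Martin oxidation gives the aldehyde F4;
- boron enolate 34 adds to it to give the Evans syn-aldol adduct F5;
- TBSOTf/2,6-lutidine gives the bis-silyl compound F6 and, after aqueous work-up, the acid F7;
- LiBH4 gives the hydroxy acid F8, which lactonises on acidification, and the route is rejoined at 41.

Third: step 21. Oxidative addition and transmetalation at the hindered tetrasubstituted enol triflate may be slow, so that protodeboronation and β-hydride elimination of the alkylpalladium take over. The fallback changes the nucleophile to an alkylzinc (Negishi coupling). It sets out from lactone 39: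
- borane 40, made as in step 21, is oxidised (NaBO3·4H2O, THF/H2O) to the primary alcohol F9;
- I2, PPh3 and imidazole convert it to the iodide F10;
- zinc insertion (Zn dust, LiCl, THF) gives the alkylzinc iodide F11;
- coupling with 20 (Pd2(dba)3, SPhos, THF/NMP) rejoins the route at 41.

**Further compounds**

F1 | step 7 | (S)-6-methyl-6-[(Z)-3-oxobut-1-enyl]-1,4-dioxaspiro[4.5]decan-7-one | CC(=O)/C=C\[C@]1(C)C2(OCCO2)CCCC1=O
F2 | step 18 | O-borylated B-alkyl-9-borabicyclo[3.3.1]nonane from 28 | CC(C)(C)[Si](C)(C)OC/C(CCB1C2CCCC1CCC2)=C\CCOB1C2CCCC1CCC2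
F3 | step 18 | (3Z)-4-({[tert-butyl(dimethyl)silyl]oxy}methyl)-6-[(4aS,8aS)-2,5,5,8a-tetramethyl-3,4,4a,5,6,7,8,8a-octahydronaphthalen-1-yl]hex-3-en-1-ol | CC1=C(CC/C(=C/CCO)CO[Si](C)(C)C(C)(C)C)[C@@]2(C)CCCC(C)(C)[C@@H]2CC1
F4 | step 18 | (3Z)-4-({[tert-butyl(dimethyl)silyl]oxy}methyl)-6-[(4aS,8aS)-2,5,5,8a-tetramethyl-3,4,4a,5,6,7,8,8a-octahydronaphthalen-1-yl]hex-3-enal | CC1=C(CC/C(=C/CC=O)CO[Si](C)(C)C(C)(C)C)[C@@]2(C)CCCC(C)(C)[C@@H]2CC1
F5 | step 18 | Evans syn-aldol adduct of 33 and F4 (tert-butyl ester, free 16R carbinol, 17S-configured imide carbon as in 35) | CC1=C(CC/C(=C/C[C@@H](O)[C@H](CC(=O)OC(C)(C)C)C(=O)N3[C@@H](Cc4ccccc4)COC3=O)CO[Si](C)(C)C(C)(C)C)[C@@]2(C)CCCC(C)(C)[C@@H]2CC1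
F6 | step 18 | C16 TBS ether and TBS ester from F5 | CC1=C(CC/C(=C/C[C@@H](O[Si](C)(C)C(C)(C)C)[C@H](CC(=O)O[Si](C)(C)C(C)(C)C)C(=O)N3[C@@H](Cc4ccccc4)COC3=O)CO[Si](C)(C)C(C)(C)C)[C@@]2(C)CCCC(C)(C)[C@@H]2CC1
F7 | step 18 | C16 TBS ether carboxylic acid (imide intact) | CC1=C(CC/C(=C/C[C@@H](O[Si](C)(C)C(C)(C)C)[C@H](CC(=O)O)C(=O)N3[C@@H](Cc4ccccc4)COC3=O)CO[Si](C)(C)C(C)(C)C)[C@@]2(C)CCCC(C)(C)[C@@H]2CC1
F8 | step 18 | γ-hydroxy acid (C20 hydroxymethyl, C19 acid, C16 TBS ether) | CC1=C(CC/C(=C/C[C@@H](O[Si](C)(C)C(C)(C)C)[C@H](CC(=O)O)CO)CO[Si](C)(C)C(C)(C)C)[C@@]2(C)CCCC(C)(C)[C@@H]2CC1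
F9 | step 21 | (4R)-4-[(1R,3Z)-1-{[tert-butyl(dimethyl)silyl]oxy}-4-({[tert-butyl(dimethyl)silyl]oxy}methyl)-6-hydroxyhex-3-en-1-yl]oxolan-2-one | CC(C)(C)[Si](C)(C)OC/C(CCO)=C\C[C@@H](O[Si](C)(C)C(C)(C)C)[C@H]1COC(=O)C1
F10 | step 21 | (4R)-4-[(1R,3Z)-1-{[tert-butyl(dimethyl)silyl]oxy}-4-({[tert-butyl(dimethyl)silyl]oxy}methyl)-6-iodohex-3-en-1-yl]oxolan-2-one | CC(C)(C)[Si](C)(C)OC/C(CCI)=C\C[C@@H](O[Si](C)(C)C(C)(C)C)[C@H]1COC(=O)C1
F11 | step 21 | alkylzinc iodide from F10 (zinc on C11) | CC(C)(C)[Si](C)(C)OC/C(CC[Zn]I)=C\C[C@@H](O[Si](C)(C)C(C)(C)C)[C@H]1COC(=O)C1
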